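**Assumption:** the target has no stereogenic centre (each quaternary ring carbon carries two identical methyl groups), so there is no enantiomer to choose; all compounds are achiral unless noted and are drawn in the enol tautomer of the given SMILES.

## Retrosynthetic overview

1. The target is two acylfilicinic acid rings (ring A butanoyl, ring B propanoyl) joined by one CH2. The key cut is the ring A carbon–CH2 bond.
2. That bond is made by a palladium-catalysed union of ring A as its phenyliodonium ylide (an enolonium equivalent, acceptor at the 1,3-dione α-carbon) with a ring B–CH2–B(pin) carbon (a boron homoenolate). The dione α-carbon and the C–B carbon are both donors in their ordinary forms, and the polarity-differentiated partners cannot give homodimers.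
3. The CH2 comes from ICH2Bpin, attached to ring B by C-alkylation of its dianion and then used as the nucleophile.
4. Each ring comes from a commercial acylphloroglucinol by dearomatising gem-C-dimethylation.
5. No ring is formed in the route: both carbocycles are bought as benzene rings. Ring A is finished first (steps 1–2), ring B second (step 3), and the union is last (step 4).

## Route

**Step 1**
Reactants: 1 2′,4′,6′-trihydroxybutyrophenone; 2 iodomethane
Product: 4 butyrylfilicinic acid (2-butanoyl-3,5-dihydroxy-4,4-dimethylcyclohexa-2,5-dien-1-one), via 3-methylphlorobutyrophenone 3 (not isolated)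
Conditions: NaOMe (3 equiv), MeI (2.2 equiv), MeOH, 0 °C to rt; then 1 M HCl
Reagents that add atoms: iodomethane, CI
Why: Dearomatising C-alkylation of the phloroglucinol polyanion, in which the second methyl enters the already methylated, most electron-rich ring carbon to give the gem-dimethyl triketone (the standard preparation of acylfilicinic acids; modest yield, with the aromatic 3,5-dimethyl and trimethyl by-products removed by crystallisation); no stereocentre is formed.

**Step 2**
Reactants: 4 butyrylfilicinic acid; 5 (diacetoxyiodo)benzene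
Product: 6 phenyliodonium ylide of 4 (6-butanoyl-5-hydroxy-4,4-dimethyl-3-oxo-2-(phenyliodonio)cyclohexa-1,5-dien-1-olate, zwitterion)
Conditions: PhI(OAc)2 (1.05 equiv), CH2Cl2, 0 °C to rt; precipitate with Et2O, filter
Reagents that add atoms: (diacetoxyiodo)benzene, CC(=O)OI(OC(C)=O)c1ccccc1
Why: Iodonium ylide formation, in which a cyclic 1,3-dione with a free 2-position exchanges both acetates on trivalent iodine (loss of 2 AcOH) to give a stable zwitterion; only the unsubstituted ring carbon of 4 can react, and it becomes an acceptor centre.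

**Step 3**
Reactants: 7 flopropione (1-(2,4,6-trihydroxyphenyl)propan-1-one); 2 iodomethane
Product: 9 propionylfilicinic acid (3,5-dihydroxy-4,4-dimethyl-2-propanoylcyclohexa-2,5-dien-1-one), via 3-methylflopropione 8 (not isolated)
Conditions: NaOMe (3 equiv), MeI (2.2 equiv), MeOH, 0 °C to rt; then 1 M HCl
Reagents that add atoms: iodomethane, CI
Why: The same dearomatising gem-C-dimethylation of a phloroglucinol polyanion as in step 1 (enolate C-alkylation); no stereocentre is formed.

**Step 4**
Reactants: 9 propionylfilicinic acid; 10 2-(iodomethyl)-4,4,5,5-tetramethyl-1,3,2-dioxaborolane; 6 phenyliodonium ylide of butyrylfilicinic acid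
Product: 12 target, 2-butanoyl-6-[(2,4-dihydroxy-3,3-dimethyl-6-oxo-5-propanoylcyclohexa-1,4-dien-1-yl)methyl]-3,5-dihydroxy-4,4-dimethylcyclohexa-2,5-dien-1-one, via borylmethyl trione 11 (not isolated)
Conditions: 9, LiOt-Bu (2.0 equiv), THF, −20 °C; 10 (0.95 equiv), −20 °C to rt; then 6 (1.3 equiv), Pd(OAc)2 (5 mol %), P(t-Bu)3·HBF4 (10 mol %), LiOH·H2O (3 equiv), degassed THF–H2O 4:1, rt; 1 M HCl
Reagents that add atoms: 2-(iodomethyl)-4,4,5,5-tetramethyl-1,3,2-dioxaborolane, ICB1OC(C)(C)C(C)(C)O1
Why: Proposed new method: the dilithium dianion of 9 is C-alkylated at its free ring carbon by the very SN2-reactive α-boryl iodide 10 (the site at which acylfilicinic acids are C-methylated; malonate-type anions are known to be C-alkylated by halomethylboronates), giving the boron homoenolate 11, whose neighbouring enolate oxygen chelates boron into an activated "ate" form; zerovalent palladium then inserts into the ring C–I bond of the enolonium equivalent 6 with loss of PhI, the CH2 group (no β-hydrogen) is transmetallated from boron, and reductive elimination forms the ring A–CH2 bond in a Suzuki–Miyaura-type cross-coupling. The closest known reactions are the palladium-catalysed Suzuki-type coupling of phenyliodonium zwitterions of cyclic 1,3-dicarbonyls with boronic acids and the cross-coupling of β-boryl carbonyl compounds with C(sp2) electrophiles. Ylide 6 is used in excess so that the liberated PhI does not compete for 11, and no stereocentre is formed.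

## Compound list

1 | 2′,4′,6′-trihydroxybutyrophenone, 1-(2,4,6-trihydroxyphenyl)butan-1-one | CCCC(=O)c1c(O)cc(O)cc1O | starting material
2 | iodomethane | CI | starting material
3 | 3-methylphlorobutyrophenone, 1-(2,4,6-trihydroxy-3-methylphenyl)butan-1-one | CCCC(=O)c1c(O)cc(O)c(C)c1O | intermediate (not isolated)
4 | butyrylfilicinic acid, 2-butanoyl-3,5-dihydroxy-4,4-dimethylcyclohexa-2,5-dien-1-one | CCCC(=O)C1=C(O)C(C)(C)C(O)=CC1=O | intermediate
5 | (diacetoxyiodo)benzene | CC(=O)OI(OC(C)=O)c1ccccc1 | starting material
6 | phenyliodonium ylide of 4, 6-butanoyl-5-hydroxy-4,4-dimethyl-3-oxo-2-(phenyliodonio)cyclohexa-1,5-dien-1-olate (zwitterion, one tautomer drawn) | CCCC(=O)C1=C(O)C(C)(C)C(=O)C(=C1[O-])[I+]c1ccccc1 | intermediate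
7 | flopropione, 1-(2,4,6-trihydroxyphenyl)propan-1-one | CCC(=O)c1c(O)cc(O)cc1O | starting material
8 | 3-methylflopropione, 1-(2,4,6-trihydroxy-3-methylphenyl)propan-1-one | CCC(=O)c1c(O)cc(O)c(C)c1O | intermediate (not isolated)
9 | propionylfilicinic acid, 3,5-dihydroxy-4,4-dimethyl-2-propanoylcyclohexa-2,5-dien-1-one | CCC(=O)C1=C(O)C(C)(C)C(O)=CC1=O | intermediate
10 | 2-(iodomethyl)-4,4,5,5-tetramethyl-1,3,2-dioxaborolane (ICH2Bpin) | ICB1OC(C)(C)C(C)(C)O1 | starting material
11 | borylmethyl trione, 3,5-dihydroxy-4,4-dimethyl-2-propanoyl-6-[(4,4,5,5-tetramethyl-1,3,2-dioxaborolan-2-yl)methyl]cyclohexa-2,5-dien-1-one | CCC(=O)C1=C(O)C(C)(C)C(O)=C(CB2OC(C)(C)C(C)(C)O2)C1=O | intermediate (not isolated)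
12 | target, 2-butanoyl-6-[(2,4-dihydroxy-3,3-dimethyl-6-oxo-5-propanoylcyclohexa-1,4-dien-1-yl)methyl]-3,5-dihydroxy-4,4-dimethylcyclohexa-2,5-dien-1-one (achiral) | CCCC(=O)C1=C(O)C(C)(C)C(O)=C(CC2=C(O)C(C)(C)C(O)=C(C(=O)CC)C2=O)C1=O | target

## Step count and risks

Total steps: 4. Longest linear sequence: 3 (1 → 4 → 6 → 12).

**Step 4 (most likely to fail).** The dianion of 9 may be O-alkylated, 11 may protodeboronate, the triketones may sequester palladium, or sp3 transmetallation and reductive elimination onto the dione carbon may be too slow. The fallback sets out from 9, keeps ylide 6 as the acceptor, and comes back to the route at 12. Compound 9 is condensed with aqueous formaldehyde and thiophenol (Et3N cat., EtOH, rt) to the sulfide 3,5-dihydroxy-4,4-dimethyl-6-[(phenylsulfanyl)methyl]-2-propanoylcyclohexa-2,5-dien-1-one F1. Rh2(OAc)4-catalysed carbene transfer from 6 to the sulfur of F1 (CH2Cl2, rt to 40 °C) gives the S-phenyl sulfonium ylide F2. On warming, F2 undergoes a [1,2]-shift (Stevens rearrangement) of the CH2 group from sulfur to the ylide carbon, giving the racemic α-phenylsulfanyl trione F3. Zn dust in AcOH at rt then cleaves the C–S bond, removing the only stereocentre, and gives 12.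

**Step 2.** PhI(OAc)2 may over-oxidise the electron-rich enol, or the zwitterion with its free acidic enol may be too labile to store. The fallback sets out from 4 and comes back at 12. Regitz diazo transfer (p-acetamidobenzenesulfonyl azide, Et3N, MeCN, 0 °C) at the free ring carbon gives 2-butanoyl-6-diazo-3-hydroxy-4,4-dimethylcyclohex-2-ene-1,5-dione F4, a bench-stable carbene precursor that plays the same acceptor role. With boronate 11 made in the flask as in step 4, [Rh(cod)OH]2 (cat.), aqueous KOH and dioxane at 40 °C, the CH2 group is transmetallated to monovalent rhodium. F4 then forms a rhodium carbene with loss of N2, and 1,2-migration of the CH2 group to the carbene carbon followed by protonation of the rhodium enolate gives 12.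

**Step 1 (step 3 is the same reaction and carries the same risk).** The gem-dimethyl product may be a minor component beside the aromatic 3,5-dimethyl and over-methylated products. The fallback sets out from iodomethane 2, installs both methyl groups before the ring exists, and comes back at 4. Compound 2 dimethylates dimethyl malonate (NaOMe, MeOH) at its only alkylatable carbon to give dimethyl 2,2-dimethylpropanedioate F5. The dianion of commercial heptane-2,4-dione (LDA, 2 equiv, THF, −78 to 0 °C) is acylated at its terminal methyl carbon by F5 (Claisen condensation) to give methyl 2,2-dimethyl-3,5,7-trioxodecanoate F6. NaOMe in refluxing MeOH then closes the six-membered ring by Dieckmann-type attack of C-6 on the ester, giving 4.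

## Further compounds

F1 | step 4 | 3,5-dihydroxy-4,4-dimethyl-6-[(phenylsulfanyl)methyl]-2-propanoylcyclohexa-2,5-dien-1-one | CCC(=O)C1=C(O)C(C)(C)C(O)=C(CSc2ccccc2)C1=O
F2 | step 4 | S-phenyl sulfonium ylide, 6-butanoyl-2-{[(2,4-dihydroxy-3,3-dimethyl-6-oxo-5-propanoylcyclohexa-1,4-dien-1-yl)methyl](phenyl)sulfonio}-5-hydroxy-4,4-dimethyl-3-oxocyclohexa-1,5-dien-1-olate | CCCC(=O)C1=C(O)C(C)(C)C(=O)C(=C1[O-])[S+](c1ccccc1)CC1=C(O)C(C)(C)C(O)=C(C(=O)CC)C1=O
F3 | step 4 | racemic 2-butanoyl-6-[(2,4-dihydroxy-3,3-dimethyl-6-oxo-5-propanoylcyclohexa-1,4-dien-1-yl)methyl]-3-hydroxy-4,4-dimethyl-6-(phenylsulfanyl)cyclohex-2-ene-1,5-dione | CCCC(=O)C1=C(O)C(C)(C)C(=O)C(Sc2ccccc2)(CC2=C(O)C(C)(C)C(O)=C(C(=O)CC)C2=O)C1=O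
F4 | step 2 | 2-butanoyl-6-diazo-3-hydroxy-4,4-dimethylcyclohex-2-ene-1,5-dione | CCCC(=O)C1=C(O)C(C)(C)C(=O)C(=[N+]=[N-])C1=O
F5 | step 1 | dimethyl 2,2-dimethylpropanedioate | COC(=O)C(C)(C)C(=O)OC
F6 | step 1 | methyl 2,2-dimethyl-3,5,7-trioxodecanoate | CCCC(=O)CC(=O)CC(=O)C(C)(C)C(=O)OC
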